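The 1-hydroxypyrazin-2-one ring is read as the aromatic, O5-methylated lactim tautomer of a 6-alkylidenepiperazine-2,5-dione, and its N1–C6 bond is disconnected to an open-chain α-keto amide. The feature exploited is that C6 and its benzylic carbon can be supplied at ketone oxidation level by an indol-3-ylpyruvoyl unit: condensation of the hydroxamate N–H (future N1) with that ketone closes the six-membered ring and installs the C6 unsaturation in one operation, so no dehydrogenation is needed. The precursor is N-[3-(7-prenylindol-3-yl)pyruvoyl]-L-alanine O-benzylhydroxamate, made from 7-bromoindole, prenyl bromide, N-acetylglycine, Boc-L-alanine and O-benzylhydroxylamine.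

Key step: step 8

Assumption 1: in step 3 the indole nitrogen is taken to be acetylated along with azlactone formation; any N–H azlactone formed instead is hydrolysed to the same acid 9 in step 4.
Assumption 2: 16 and 17 are drawn Z; the E isomers would be carried through identically, because step 10 removes the alkene geometry together with the C3 stereocentre (the target is achiral, so racemic alanine would serve equally).
Assumption 3: 14 may exist partly as its enol or as its ring tautomer 15; all forms converge in step 8.

Step 1
Reactants: 1 7-bromo-1H-indole; 2 prenyl bromide (1-bromo-3-methylbut-2-ene)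
Product: 4 7-(3-methylbut-2-en-1-yl)-1H-indole (7-prenylindole), via prenylzinc bromide 3 (not isolated)
Conditions: 2 (2.5 equiv), Zn dust, LiCl, THF, 0 °C; then 1, Pd(OAc)2 (2 mol %), CPhos (4 mol %), THF, rt
Reagents that add atoms: none
Why: Linear-selective Negishi coupling of a 3,3-disubstituted allylzinc halide with an aryl bromide: with the bulky biarylphosphine CPhos on palladium the α-bound prenyl group is reductively eliminated before it can transpose, so the unrearranged prenyl group should reach C7, and the excess of the mildly basic organozinc covers the free indole N–H.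

Step 2
Reactants: 4 7-prenylindole
Product: 6 7-(3-methylbut-2-en-1-yl)-1H-indole-3-carbaldehyde, via iminium chloride 5 (not isolated)
Conditions: POCl3, DMF, 0 °C to rt; then 2 M aq NaOH, rt to 50 °C
Reagents that add atoms: N,N-dimethylformamide, CN(C)C=O (formyl carbon); water, O (formyl oxygen)
Why: Vilsmeier–Haack formylation takes place at C3, the most nucleophilic position of the indole, far faster than at the isolated trisubstituted alkene, and aqueous base hydrolyses iminium salt 5 to the aldehyde.

Step 3
Reactants: 6 7-prenylindole-3-carbaldehyde; 7 N-acetylglycine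
Product: 8 (4Z)-4-{[1-acetyl-7-(3-methylbut-2-en-1-yl)-1H-indol-3-yl]methylidene}-2-methyl-1,3-oxazol-5(4H)-one
Conditions: NaOAc, Ac2O, 100 °C
Reagents that add atoms: acetic anhydride, CC(=O)OC(C)=O (N1-acetyl group)
Why: Erlenmeyer–Plöchl azlactone synthesis: acetic anhydride cyclodehydrates 7 to an active methylene compound that condenses with the aldehyde, made more electrophilic by concurrent N1-acetylation, to give the thermodynamically preferred Z-alkylidene azlactone under buffered conditions that spare the prenyl group.

Step 4
Reactants: 8 azlactone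
Product: 9 3-[7-(3-methylbut-2-en-1-yl)-1H-indol-3-yl]-2-oxopropanoic acid
Conditions: 2 M aq NaOH (degassed), reflux, Ar; then cold 2 M HCl to pH 2, EtOAc; used at once
Reagents that add atoms: water, O (delivered as aqueous sodium hydroxide; ketone and carboxyl oxygen atoms)
Why: Alkaline azlactone hydrolysis: hydroxide opens the lactone and cleaves both acetamides, and the liberated enamine is hydrolysed with loss of ammonia to the α-keto carboxylate, all in base, where the acid-sensitive prenyl group is safe.

Step 5
Reactants: 10 Boc-L-alanine; 11 O-benzylhydroxylamine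
Product: 12 tert-butyl [(2S)-1-(benzyloxyamino)-1-oxopropan-2-yl]carbamate (Boc-L-Ala-NHOBn)
Conditions: EDC·HCl, HOBt, CH2Cl2, 0 °C to rt
Reagents that add atoms: none
Why: Carbodiimide/HOBt amide coupling; the urethane-protected amino acid does not racemise through an oxazolone and the alkoxyamine is acylated on nitrogen.

Step 6
Reactants: 12 Boc-L-Ala-NHOBn
Product: 13 (2S)-2-amino-N-(benzyloxy)propanamide hydrochloride (H-L-Ala-NHOBn·HCl)
Conditions: 4 M HCl in dioxane, rt
Reagents that add atoms: hydrogen chloride, Cl
Why: Acidolytic Boc cleavage (loss of the tert-butyl cation, then decarboxylation) leaves the hydroxamate, the benzyl ether and the stereocentre untouched.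

Step 7
Reactants: 9 arylpyruvic acid; 13 H-L-Ala-NHOBn·HCl
Product: 14 (2S)-N-(benzyloxy)-2-({3-[7-(3-methylbut-2-en-1-yl)-1H-indol-3-yl]-2-oxopropanoyl}amino)propanamide
Conditions: EDC·HCl, HOBt, i-Pr2NEt, DMF, 0 °C to rt
Reagents that add atoms: none
Why: Carbodiimide/HOBt amide coupling of an α-keto acid with a primary amine; the only stereocentre sits on the amine partner and is not at risk, and the freshly made acid is coupled cold to limit its decomposition.

Step 8
Reactants: 14 keto amide
Product: 16 (3S,6Z)-1-(benzyloxy)-3-methyl-6-{[7-(3-methylbut-2-en-1-yl)-1H-indol-3-yl]methylidene}piperazine-2,5-dione, via cyclic carbinolamide 15 (not isolated)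
Conditions: TsOH·H2O (0.1 equiv), toluene, 80–110 °C, Dean–Stark trap, Ar
Reagents that add atoms: none
Why: Protonation activates the ketone of the α-keto amide, the N–H of the N-benzyloxy amide (more nucleophilic than an ordinary amide nitrogen because of the adjacent oxygen) adds to it to give carbinolamide 15, and acid-assisted loss of water through the N-acyliminium ion followed by loss of a benzylic proton gives the enamide conjugated with the indole, water being removed azeotropically. The closest known reaction type is the acid-catalysed cyclodehydration of N-(α-ketoacyl) amino acid amides and O-alkyl hydroxamates to 3-alkylidenepiperazine-2,5-diones. The piperazinedione ring closes at N1–C6 in 6-exo-trig mode. No stereocentre is made: C6 ends trigonal, and the alkene geometry and any epimerisation at C3 do not matter because step 10 erases both. The selectivity needed is N- over O-closure and survival of the prenyl alkene and the indole; the hydroxamate carbonyl oxygen could also reach the ketone through a six-membered ring, but that imidate adduct forms reversibly and cannot end in a conjugated amide, so the equilibrium drains through nitrogen, while the ether oxygen is blocked by benzyl. A catalytic amount of acid in a non-polar solvent keeps protonation of the trisubstituted alkene slow relative to the intramolecular condensation.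

Step 9
Reactants: 16 alkylidene piperazinedione
Product: 17 (3S,6Z)-1-(benzyloxy)-5-methoxy-3-methyl-6-{[7-(3-methylbut-2-en-1-yl)-1H-indol-3-yl]methylidene}-3,6-dihydropyrazin-2(1H)-one
Conditions: Me3OBF4 (1.5 equiv), Na2CO3, CH2Cl2, 0 °C to rt
Reagents that add atoms: trimethyloxonium tetrafluoroborate, C[O+](C)C.F[B-](F)(F)F
Why: Lactim ether formation by O-alkylation with a trialkyloxonium salt: the secondary lactam oxygen O5 is the most nucleophilic site and its N4–H is then lost to carbonate, whereas the N-benzyloxy amide at C2 cannot give a neutral product and the weakly nucleophilic indole and alkene should not compete at 0 °C.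

Step 10
Reactants: 17 lactim ether
Product: 18 1-(benzyloxy)-5-methoxy-3-methyl-6-{[7-(3-methylbut-2-en-1-yl)-1H-indol-3-yl]methyl}pyrazin-2(1H)-one
Conditions: DBU (0.5 equiv), CH2Cl2, rt
Reagents that add atoms: none
Why: Base-mediated prototropic isomerisation: DBU removes the C3–H (α to C2=O and to N4) and reprotonation of the delocalised anion at the exocyclic carbon gives the aromatic pyrazin-2(1H)-one as the thermodynamic sink, erasing the C3 stereocentre and the alkene geometry.

Step 11
Reactants: 18 N-benzyloxy pyrazinone
Product: 20 astepyrazinoxide [1-hydroxy-5-methoxy-3-methyl-6-{[7-(3-methylbut-2-en-1-yl)-1H-indol-3-yl]methyl}pyrazin-2(1H)-one], via dichloroboryl ether 19 (not isolated)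
Conditions: BCl3 (1 M in CH2Cl2, 3 equiv), pentamethylbenzene (5 equiv), CH2Cl2, −78 °C; then MeOH
Reagents that add atoms: none
Why: Lewis acid O-debenzylation: BCl3 bound to the hydroxamate-type oxygen atoms ionises the O–benzyl bond at −78 °C, pentamethylbenzene captures the benzyl cation before it can alkylate the indole, and methanolysis of 19 frees the N-hydroxy group, while the methyl ether and the alkene should survive at this temperature.

Compound list
1 | 7-bromo-1H-indole | Brc1cccc2cc[nH]c12 | starting material
2 | prenyl bromide (1-bromo-3-methylbut-2-ene) | CC(C)=CCBr | starting material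
3 | prenylzinc bromide (not isolated) | CC(C)=CC[Zn]Br | intermediate
4 | 7-(3-methylbut-2-en-1-yl)-1H-indole | CC(C)=CCc1cccc2cc[nH]c12 | intermediate
5 | N,N-dimethyl-1-[7-(3-methylbut-2-en-1-yl)-1H-indol-3-yl]methaniminium chloride (not isolated) | CC(C)=CCc1cccc2c(C=[N+](C)C)c[nH]c12.[Cl-] | intermediate
6 | 7-(3-methylbut-2-en-1-yl)-1H-indole-3-carbaldehyde | CC(C)=CCc1cccc2c(C=O)c[nH]c12 | intermediate
7 | N-acetylglycine | CC(=O)NCC(=O)O | starting material
8 | (4Z)-4-{[1-acetyl-7-(3-methylbut-2-en-1-yl)-1H-indol-3-yl]methylidene}-2-methyl-1,3-oxazol-5(4H)-one | CC(=O)n1cc(/C=C2\N=C(C)OC2=O)c2cccc(CC=C(C)C)c12 | intermediate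
9 | 3-[7-(3-methylbut-2-en-1-yl)-1H-indol-3-yl]-2-oxopropanoic acid | CC(C)=CCc1cccc2c(CC(=O)C(=O)O)c[nH]c12 | intermediate
10 | Boc-L-alanine | C[C@H](NC(=O)OC(C)(C)C)C(=O)O | starting material
11 | O-benzylhydroxylamine | NOCc1ccccc1 | starting material
12 | tert-butyl [(2S)-1-(benzyloxyamino)-1-oxopropan-2-yl]carbamate | C[C@H](NC(=O)OC(C)(C)C)C(=O)NOCc1ccccc1 | intermediate
13 | (2S)-2-amino-N-(benzyloxy)propanamide hydrochloride | C[C@H](N)C(=O)NOCc1ccccc1.Cl | intermediate
14 | (2S)-N-(benzyloxy)-2-({3-[7-(3-methylbut-2-en-1-yl)-1H-indol-3-yl]-2-oxopropanoyl}amino)propanamide | C[C@H](NC(=O)C(=O)Cc1c[nH]c2c(CC=C(C)C)cccc12)C(=O)NOCc1ccccc1 | intermediate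
15 | (3S)-1-(benzyloxy)-6-hydroxy-3-methyl-6-{[7-(3-methylbut-2-en-1-yl)-1H-indol-3-yl]methyl}piperazine-2,5-dione (C6 epimers, not isolated) | C[C@@H]1NC(=O)C(O)(Cc2c[nH]c3c(CC=C(C)C)cccc23)N(OCc2ccccc2)C1=O | intermediate
16 | (3S,6Z)-1-(benzyloxy)-3-methyl-6-{[7-(3-methylbut-2-en-1-yl)-1H-indol-3-yl]methylidene}piperazine-2,5-dione | C[C@@H]1NC(=O)/C(=C/c2c[nH]c3c(CC=C(C)C)cccc23)N(OCc2ccccc2)C1=O | intermediate
17 | (3S,6Z)-1-(benzyloxy)-5-methoxy-3-methyl-6-{[7-(3-methylbut-2-en-1-yl)-1H-indol-3-yl]methylidene}-3,6-dihydropyrazin-2(1H)-one | C[C@@H]1N=C(OC)/C(=C/c2c[nH]c3c(CC=C(C)C)cccc23)N(OCc2ccccc2)C1=O | intermediate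
18 | 1-(benzyloxy)-5-methoxy-3-methyl-6-{[7-(3-methylbut-2-en-1-yl)-1H-indol-3-yl]methyl}pyrazin-2(1H)-one | COc1nc(C)c(=O)n(OCc2ccccc2)c1Cc1c[nH]c2c(CC=C(C)C)cccc12 | intermediate
19 | 1-[(dichloroboranyl)oxy]-5-methoxy-3-methyl-6-{[7-(3-methylbut-2-en-1-yl)-1H-indol-3-yl]methyl}pyrazin-2(1H)-one (not isolated) | COc1nc(C)c(=O)n(OB(Cl)Cl)c1Cc1c[nH]c2c(CC=C(C)C)cccc12 | intermediate
20 | astepyrazinoxide, 1-hydroxy-5-methoxy-3-methyl-6-{[7-(3-methylbut-2-en-1-yl)-1H-indol-3-yl]methyl}pyrazin-2(1H)-one | COc1nc(C)c(=O)n(O)c1Cc1c[nH]c2c(CC=C(C)C)cccc12 | target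

Total step count: 11.
Longest linear sequence: 9 steps (steps 1, 2, 3, 4, 7, 8, 9, 10, 11, from 7-bromoindole); steps 5 and 6 form the side branch.

Steps most likely to fail

Step 8. Process at risk: under hot Brønsted acid the trisubstituted alkene of the prenyl group may be protonated and then cyclise onto the indole nitrogen or hydrate, and the largely enolised keto amide may close sluggishly. Fallback, from 14 back to 16: the two events of the step are separated and run without acid. Et3N (or K2CO3) in THF at rt deprotonates the acidic N-benzyloxy amide, whose anion adds to the ketone, and carbinolamide 15 is isolated. MsCl and Et3N in CH2Cl2 at 0 °C then convert its tertiary hydroxyl group into the 6-methanesulfonate of 15 F1, which is not isolated and loses methanesulfonic acid (DBU added if needed) to give 16.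

Step 4. Process at risk: oxidative degradation or self-condensation of the electron-rich, enolised indolylpyruvate in hot alkali and on acidification, with further loss during the coupling of step 7. Fallback, from 4 back to 14 (it replaces steps 2, 3, 4 and 7): the keto group is carried as its oxime until the amide bond is in place. Commercial ethyl 3-bromo-2-(hydroxyimino)propanoate (SMILES CCOC(=O)C(CBr)=NO) and Na2CO3 in CH2Cl2 at rt generate ethyl 2-nitrosoprop-2-enoate F2, which is attacked by C3 of 4 to give ethyl 2-(hydroxyimino)-3-[7-(3-methylbut-2-en-1-yl)-1H-indol-3-yl]propanoate F3; this addition of indoles to nitrosoalkenes is a standard entry to indol-3-ylpyruvate oximes. LiOH in THF–H2O gives the stable 2-(hydroxyimino)-3-[7-(3-methylbut-2-en-1-yl)-1H-indol-3-yl]propanoic acid F4. EDC·HCl, HOBt and i-Pr2NEt couple F4 with 13 to the oximino amide F5. Deoximation with buffered aqueous TiCl3 (NH4OAc, THF–H2O, rt) cleaves the N–O bond of the oxime, and the imine hydrolyses to 14.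

Step 1. Process at risk: allylic transposition at palladium, which would give the branched 1,1-dimethylallyl isomer, or protodebromination after the reagent is quenched by the N–H group next to the bromide. Fallback, returning at 4: the prenyl group is delivered by a [3,3]-sigmatropic shift, which can place only the linear isomer at C7. It does not set out from a numbered compound but replaces 1–3 by commercial indoline F6. N-Alkylation with 3-chloro-3-methylbut-1-yne (SMILES CC(C)(Cl)C#C; CuCl cat., Et3N, THF, rt) gives 1-(2-methylbut-3-yn-2-yl)indoline F7. Semihydrogenation (H2, Pd/CaCO3 poisoned with Pb(OAc)2, quinoline, EtOAc) gives 1-(2-methylbut-3-en-2-yl)indoline F8. Acid-catalysed aromatic aza-Claisen rearrangement (TsOH·H2O, MeCN–H2O, 80 °C) gives 7-(3-methylbut-2-en-1-yl)indoline F9. MnO2 in CH2Cl2 at rt dehydrogenates F9 to 4.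

Further compounds
F1 | step 8 | (3S)-1-(benzyloxy)-3-methyl-6-{[7-(3-methylbut-2-en-1-yl)-1H-indol-3-yl]methyl}-2,5-dioxopiperazin-6-yl methanesulfonate (not isolated) | C[C@@H]1NC(=O)C(OS(C)(=O)=O)(Cc2c[nH]c3c(CC=C(C)C)cccc23)N(OCc2ccccc2)C1=O
F2 | step 4 | ethyl 2-nitrosoprop-2-enoate (transient) | CCOC(=O)C(=C)N=O
F3 | step 4 | ethyl 2-(hydroxyimino)-3-[7-(3-methylbut-2-en-1-yl)-1H-indol-3-yl]propanoate (oxime geometry not defined) | CCOC(=O)C(=NO)Cc1c[nH]c2c(CC=C(C)C)cccc12
F4 | step 4 | 2-(hydroxyimino)-3-[7-(3-methylbut-2-en-1-yl)-1H-indol-3-yl]propanoic acid | OC(=O)C(=NO)Cc1c[nH]c2c(CC=C(C)C)cccc12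
F5 | step 4 | (2S)-N-(benzyloxy)-2-({2-(hydroxyimino)-3-[7-(3-methylbut-2-en-1-yl)-1H-indol-3-yl]propanoyl}amino)propanamide | C[C@H](NC(=O)C(=NO)Cc1c[nH]c2c(CC=C(C)C)cccc12)C(=O)NOCc1ccccc1
F6 | step 1 | indoline (2,3-dihydro-1H-indole; new starting material) | C1Cc2ccccc2N1
F7 | step 1 | 1-(2-methylbut-3-yn-2-yl)-2,3-dihydro-1H-indole | C#CC(C)(C)N1CCc2ccccc21
F8 | step 1 | 1-(2-methylbut-3-en-2-yl)-2,3-dihydro-1H-indole | C=CC(C)(C)N1CCc2ccccc21
F9 | step 1 | 7-(3-methylbut-2-en-1-yl)-2,3-dihydro-1H-indole | CC(C)=CCc1cccc2c1NCC2
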